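**Plan**

- Backbone locants used throughout: C1–C5 pentyl, C6–C9 the oxolane carbons (the ring oxygen joins C6 and C9, OH on C7), C10 the myristoyloxy carbon, C11–C19 the chain ending in C18=C19.
- Cuts: the ester C–O at O10; the ring bond O6–C9 together with C10–O (one oxidative event on a 5-hydroxy-(9E)-alkene); C9=C10 back to an alkyne; C8–C9 and C4–C5 at the two CH2 ends of (2S,3S)-1,2:3,4-diepoxybutane; C10–C11 by acetylide alkylation.
- Enabling feature: the ring oxygen on C9 and the ester oxygen on C10 are vicinal and threo, and the C6 and C9 substituents of the oxolane are trans. This is the imprint of a syn addition of a C6-bound metal alkoxide and a metal oxo across an E C9=C10 double bond.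
- Forward order: C9–C19 enyne; C8–C9 (first epoxide); silylation of O7; C4–C5 (second epoxide, frees O6–H); alkyne to E-alkene; closure of the single ring by the perrhenate step; acylation of O10; desilylation.
- Stereochemistry: C6 and C7 come unchanged from the tartrate-derived bis-epoxide; C9 is induced by C6 (2,5-trans closure) and C10 follows from the E geometry and the syn addition in the key step.

Key step: step 6

Remark: (2S,3S)-1,2:3,4-diepoxybutane is assumed to be purchasable as the single enantiomer (it is otherwise one base-mediated step from L-threitol 1,4-dimesylate).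

**Route**

Step 1
Reactants: 1 9-bromonon-1-ene; 2 lithium acetylide–ethylenediamine complex
Product: 3 undec-10-en-1-yne
Conditions: DMSO, 0 °C to rt
Reagents that add atoms: none
Why: SN2 alkylation of an acetylide anion by a primary alkyl bromide in a dipolar aprotic solvent, which should be clean because the remote terminal alkene is inert to the reagent; no stereocentre is formed.

Step 2
Reactants: 3 undec-10-en-1-yne; 4 (2S,3S)-1,2:3,4-diepoxybutane
Product: 6 (1S)-1-[(2S)-oxiran-2-yl]tridec-12-en-3-yn-1-ol, via lithium undec-10-en-1-ynide 5 (not isolated)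
Conditions: n-BuLi, THF, −78 °C; BF3·OEt2; 4 (2 equiv), −78 °C; then H2O
Reagents that add atoms: none
Why: Yamaguchi–Hirao alkynylation, that is the BF3-assisted SN2 opening of an epoxide by a lithium alkynide, which attacks a terminal CH2 of the C2-symmetric bis-epoxide so that both ends are equivalent, neither stereocentre is touched and the hydroxyl set free is the future O7–H; the excess of 4 should hold the reaction at the first opening.

Step 3
Reactants: 6 (1S)-1-[(2S)-oxiran-2-yl]tridec-12-en-3-yn-1-ol
Product: 7 triisopropyl{[(1S)-1-[(2S)-oxiran-2-yl]tridec-12-en-3-yn-1-yl]oxy}silane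
Conditions: TIPSOTf, 2,6-lutidine, CH2Cl2, −78 to 0 °C
Reagents that add atoms: triisopropylsilyl trifluoromethanesulfonate (TIPSOTf), CC(C)[Si](OS(=O)(=O)C(F)(F)F)(C(C)C)C(C)C
Why: Silyl ether formation from a secondary alcohol with a silyl triflate and a hindered pyridine base at low temperature, which the epoxide should survive; the bulky triisopropylsilyl group is chosen because it is slow to migrate to a neighbouring alkoxide, stands up to acid and does not coordinate rhenium.

Step 4
Reactants: 7 triisopropyl{[(1S)-1-[(2S)-oxiran-2-yl]tridec-12-en-3-yn-1-yl]oxy}silane; 8 butylmagnesium chloride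
Product: 9 (6S,7S)-7-[(triisopropylsilyl)oxy]nonadec-18-en-9-yn-6-ol
Conditions: CuI (10 mol %), THF, −40 to −20 °C; then aq NH4Cl
Reagents that add atoms: none
Why: Copper-catalysed SN2 opening of a terminal epoxide by a Grignard reagent at the unsubstituted carbon, which completes the pentyl chain and sets free only O6–H without touching the C6 or C7 configuration, while the internal alkyne and the terminal alkene do not react with a catalytic cuprate at low temperature.

Step 5
Reactants: 9 (6S,7S)-7-[(triisopropylsilyl)oxy]nonadec-18-en-9-yn-6-ol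
Product: 10 (6S,7S,9E)-7-[(triisopropylsilyl)oxy]nonadeca-9,18-dien-6-ol
Conditions: Na, NH3(l)/THF, −33 °C; then solid NH4Cl
Reagents that add atoms: none
Why: Dissolving-metal reduction of an internal alkyne, in which the vinyl radical and vinyl anion intermediates adopt the trans geometry before protonation by ammonia and so give the E alkene, while the isolated terminal alkene, the silyl ether and the homopropargylic C–O bond are not reduced in the absence of an added alcohol.

Step 6
Reactants: 10 (6S,7S,9E)-7-[(triisopropylsilyl)oxy]nonadeca-9,18-dien-6-ol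
Product: 13 (1R)-1-[(2R,4S,5S)-5-pentyl-4-[(triisopropylsilyl)oxy]oxolan-2-yl]dec-9-en-1-ol, via alkyl perrhenate ester 11 (not isolated), via cyclised pentavalent rhenium alkoxide 12 (not isolated)
Conditions: CF3CO2ReO3 (preformed from Re2O7 and (CF3CO)2O in THF), CH2Cl2, 0 °C to rt; then H2O
Reagents that add atoms: trifluoroacetyl perrhenate CF3CO2ReO3, O=C(O[Re](=O)(=O)=O)C(F)(F)F
Why: The C6 hydroxyl exchanges onto heptavalent rhenium to give the alkyl perrhenate 11, whose O–Re=O unit adds suprafacially across the tethered C9=C10 alkene (formal [3+2] addition, or [2+2] addition followed by a 1,2-shift), so that O6 bonds to C9 and an oxo oxygen to C10 while rhenium falls to the pentavalent state, and hydrolysis of 12 then frees the C10 alcohol. The closest known reaction type is the perrhenate-mediated syn-oxidative cyclisation of 5-hydroxyalkenes (bishomoallylic alcohols) to trans-2,5-disubstituted 2-(hydroxyalkyl)oxolanes. The oxolane closes in the 5-exo-trig mode by attack of O6 on C9; the 6-endo attack of O6 on C10 is disfavoured by the compact metallacyclic transition state, and O7 cannot take part because it is blocked as the silyl ether. C9 is controlled by the C6 stereocentre: the pentyl group should take a pseudo-equatorial place in the cyclic transition state and the alkene should add on the face that puts C10 trans to it, and since the C7 silyloxy group lies on the same side as pentyl, both substituents push the same way; C10 is controlled by the E geometry of the alkene together with the syn addition, which translates into the threo (9R,10R) pair. The step needs 2,5-trans over 2,5-cis selectivity, which the bulky non-coordinating silyl ether should secure by keeping O7 off the metal, and chemoselectivity for C9=C10 over the terminal C18=C19 alkene, which follows because only an alkene that can reach the rhenium-bound alkoxide through a five-membered ring is oxidised.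

Step 7
Reactants: 13 (1R)-1-[(2R,4S,5S)-5-pentyl-4-[(triisopropylsilyl)oxy]oxolan-2-yl]dec-9-en-1-ol; 14 tetradecanoyl chloride
Product: 15 (1R)-1-[(2R,4S,5S)-5-pentyl-4-[(triisopropylsilyl)oxy]oxolan-2-yl]dec-9-en-1-yl tetradecanoate
Conditions: pyridine, DMAP (cat.), CH2Cl2, 0 °C to rt
Reagents that add atoms: none
Why: DMAP-catalysed acylation (nucleophilic catalysis through the acylpyridinium ion) of the only free hydroxyl, O10–H, by an acid chloride, so that the myristate can reach no other oxygen and the C10 configuration is retained.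

Step 8
Reactants: 15 (1R)-1-[(2R,4S,5S)-5-pentyl-4-[(triisopropylsilyl)oxy]oxolan-2-yl]dec-9-en-1-yl tetradecanoate
Product: 16 (1R)-1-[(2R,4S,5S)-4-hydroxy-5-pentyloxolan-2-yl]dec-9-en-1-yl tetradecanoate
Conditions: HF·pyridine, THF, 0 °C to rt
Reagents that add atoms: none
Why: Fluoride-driven cleavage of a silyl ether (formation of the strong Si–F bond) under mildly acidic conditions that should neither hydrolyse the ester nor let the acyl group migrate, since O7 and the C10 ester lie on opposite faces of the oxolane, and that leave the terminal alkene untouched.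

**Compound list**

1 | 9-bromonon-1-ene | BrCCCCCCCC=C | starting material
2 | lithium acetylide–ethylenediamine complex | [Li]C#C.NCCN | starting material
3 | undec-10-en-1-yne | C#CCCCCCCCC=C | intermediate
4 | (2S,3S)-1,2:3,4-diepoxybutane | C1O[C@@H]1[C@@H]1CO1 | starting material
5 | lithium undec-10-en-1-ynide | [Li]C#CCCCCCCCC=C | intermediate
6 | (1S)-1-[(2S)-oxiran-2-yl]tridec-12-en-3-yn-1-ol | C=CCCCCCCCC#CC[C@H](O)[C@@H]1CO1 | intermediate
7 | triisopropyl{[(1S)-1-[(2S)-oxiran-2-yl]tridec-12-en-3-yn-1-yl]oxy}silane | C=CCCCCCCCC#CC[C@H](O[Si](C(C)C)(C(C)C)C(C)C)[C@@H]1CO1 | intermediate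
8 | butylmagnesium chloride | CCCC[Mg]Cl | starting material
9 | (6S,7S)-7-[(triisopropylsilyl)oxy]nonadec-18-en-9-yn-6-ol | CCCCC[C@H](O)[C@@H](O[Si](C(C)C)(C(C)C)C(C)C)CC#CCCCCCCCC=C | intermediate
10 | (6S,7S,9E)-7-[(triisopropylsilyl)oxy]nonadeca-9,18-dien-6-ol | CCCCC[C@H](O)[C@@H](O[Si](C(C)C)(C(C)C)C(C)C)C/C=C/CCCCCCCC=C | intermediate
11 | (6S,7S,9E)-7-[(triisopropylsilyl)oxy]nonadeca-9,18-dien-6-yl perrhenate (heptavalent rhenium ester at O6) | CCCCC[C@H](O[Re](=O)(=O)=O)[C@@H](O[Si](C(C)C)(C(C)C)C(C)C)C/C=C/CCCCCCCC=C | intermediate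
12 | dioxorhenium alkoxide (pentavalent rhenium) at O10 of the cyclised product 13 | C=CCCCCCCC[C@@H](O[Re](=O)=O)[C@H]1C[C@H](O[Si](C(C)C)(C(C)C)C(C)C)[C@H](CCCCC)O1 | intermediate
13 | (1R)-1-[(2R,4S,5S)-5-pentyl-4-[(triisopropylsilyl)oxy]oxolan-2-yl]dec-9-en-1-ol | C=CCCCCCCC[C@@H](O)[C@H]1C[C@H](O[Si](C(C)C)(C(C)C)C(C)C)[C@H](CCCCC)O1 | intermediate
14 | tetradecanoyl chloride | CCCCCCCCCCCCCC(=O)Cl | starting material
15 | (1R)-1-[(2R,4S,5S)-5-pentyl-4-[(triisopropylsilyl)oxy]oxolan-2-yl]dec-9-en-1-yl tetradecanoate | C=CCCCCCCC[C@@H](OC(=O)CCCCCCCCCCCCC)[C@H]1C[C@H](O[Si](C(C)C)(C(C)C)C(C)C)[C@H](CCCCC)O1 | intermediate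
16 | (1R)-1-[(2R,4S,5S)-4-hydroxy-5-pentyloxolan-2-yl]dec-9-en-1-yl tetradecanoate | C=CCCCCCCC[C@@H](OC(=O)CCCCCCCCCCCCC)[C@H]1C[C@H](O)[C@H](CCCCC)O1 | target

**Step count and risks**

Total step count: 8. Longest linear sequence: 8 steps (1 → 3 → 6 → 7 → 9 → 10 → 13 → 15 → 16); 4, 8 and 14 enter at steps 2, 4 and 7.

Steps most likely to fail:

Step 6. The process at risk is loss of 2,5-facial control in the oxo-rhenium addition (for instance if O7 coordinates the metal), or acid-induced loss of the silyl group before cyclisation. The fallback replaces the single syn addition by an anti addition followed by inversion. Setting out from 10, a Shi epoxidation of the E C9=C10 alkene with the L-sorbose-derived enantiomer of the fructose ketone catalyst (KHSO5, K2CO3 buffer, MeCN/dimethoxymethane/H2O, 0 °C), in which the E-disubstituted alkene should react ahead of the terminal one, should give (6S,7S,9S,10S)-9,10-epoxy-7-[(triisopropylsilyl)oxy]nonadec-18-en-6-ol F1. Catalytic camphorsulfonic acid in CH2Cl2 should then close the ring by 5-exo SN2 attack of O6 on C9 with inversion, giving the C10 epimer (1S)-1-[(2R,4S,5S)-5-pentyl-4-[(triisopropylsilyl)oxy]oxolan-2-yl]dec-9-en-1-ol F2. A Mitsunobu esterification of F2 with tetradecanoic acid (PPh3, DIAD, THF) inverts C10 and installs the myristate in one operation, coming back to the route at 15, so that step 7 is not needed.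

Step 5. The process at risk is 1,2-migration of the silyl group from O7 to the neighbouring sodium alkoxide on O6 under the basic reduction conditions, which would scramble the differentiation of the two oxygens. Setting out from 9, the C6 hydroxyl is first capped (TESCl, imidazole, DMF) as (6S,7S)-6-[(triethylsilyl)oxy]-7-[(triisopropylsilyl)oxy]nonadec-18-en-9-yne F3, so that no alkoxide can form next to the silyl ether. The Na/NH3 reduction then gives (6S,7S,9E)-6-[(triethylsilyl)oxy]-7-[(triisopropylsilyl)oxy]nonadeca-9,18-diene F4. PPTS in MeOH at 0 °C removes the triethylsilyl group selectively and the route is rejoined at 10.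

Step 2. The process at risk is over-reaction, that is a second alkynylation of the surviving epoxide and Lewis-acid-induced decomposition of the bis-epoxide. The fallback reverses the order of the two openings, so that BF3 only ever meets a mono-epoxide. Setting out from 4 and 8, CuI-catalysed opening of one epoxide (4 in excess, THF, −40 °C) should give (1S)-1-[(2S)-oxiran-2-yl]hexan-1-ol F5. NaH and 4-methoxybenzyl chloride (Bu4NI, THF, 0 °C) give (2S)-2-[(1S)-1-[(4-methoxybenzyl)oxy]hexyl]oxirane F6. The alkynide 5 with BF3·OEt2 (THF, −78 °C) opens the remaining epoxide to (6S,7S)-6-[(4-methoxybenzyl)oxy]nonadec-18-en-9-yn-7-ol F7. TIPSOTf and 2,6-lutidine give triisopropyl{[(6S,7S)-6-[(4-methoxybenzyl)oxy]nonadec-18-en-9-yn-7-yl]oxy}silane F8. DDQ in CH2Cl2/pH 7 buffer removes the 4-methoxybenzyl group and the route is rejoined at 9.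

Further compounds
F1 | step 6 | (6S,7S,9S,10S)-9,10-epoxy-7-[(triisopropylsilyl)oxy]nonadec-18-en-6-ol | CCCCC[C@H](O)[C@@H](O[Si](C(C)C)(C(C)C)C(C)C)C[C@@H]1O[C@H]1CCCCCCCC=C
F2 | step 6 | (1S)-1-[(2R,4S,5S)-5-pentyl-4-[(triisopropylsilyl)oxy]oxolan-2-yl]dec-9-en-1-ol | C=CCCCCCCC[C@H](O)[C@H]1C[C@H](O[Si](C(C)C)(C(C)C)C(C)C)[C@H](CCCCC)O1
F3 | step 5 | (6S,7S)-6-[(triethylsilyl)oxy]-7-[(triisopropylsilyl)oxy]nonadec-18-en-9-yne | CCCCC[C@H](O[Si](CC)(CC)CC)[C@@H](O[Si](C(C)C)(C(C)C)C(C)C)CC#CCCCCCCCC=C
F4 | step 5 | (6S,7S,9E)-6-[(triethylsilyl)oxy]-7-[(triisopropylsilyl)oxy]nonadeca-9,18-diene | CCCCC[C@H](O[Si](CC)(CC)CC)[C@@H](O[Si](C(C)C)(C(C)C)C(C)C)C/C=C/CCCCCCCC=C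
F5 | step 2 | (1S)-1-[(2S)-oxiran-2-yl]hexan-1-ol | CCCCC[C@H](O)[C@@H]1CO1
F6 | step 2 | (2S)-2-[(1S)-1-[(4-methoxybenzyl)oxy]hexyl]oxirane | CCCCC[C@H](OCc1ccc(OC)cc1)[C@@H]1CO1
F7 | step 2 | (6S,7S)-6-[(4-methoxybenzyl)oxy]nonadec-18-en-9-yn-7-ol | CCCCC[C@H](OCc1ccc(OC)cc1)[C@@H](O)CC#CCCCCCCCC=C
F8 | step 2 | triisopropyl{[(6S,7S)-6-[(4-methoxybenzyl)oxy]nonadec-18-en-9-yn-7-yl]oxy}silane | CCCCC[C@H](OCc1ccc(OC)cc1)[C@@H](O[Si](C(C)C)(C(C)C)C(C)C)CC#CCCCCCCCC=C
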